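**Plan**

- Target: (1S,2S)-1-(4-hydroxy-3-methoxyphenyl)-2-(4-hydroxy-3,5-dimethoxyphenyl)propane-1,3-diol, with ring A on C1 and ring B on C2. The C1 hydroxyl and the C3 hydroxymethyl are 1,3 to each other across C2, so C3, its oxygen and the C1 oxygen can come from two formaldehyde units laid across a C1=C2 alkene.
- Retrosynthesis: the diol is tied into a 1,3-dioxane; the C2–C3 and C1–O bonds are cut (Prins) to an E-stilbene and two CH2O; the C1=C2 bond is cut (Horner–Wadsworth–Emmons) into a ring A benzylphosphonate and a ring B aldehyde.
- Forward: the chain is joined by olefination (step 4); the only ring formed is the dioxane (step 5), reopened in step 8.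
- Protecting groups: ring A benzyl ether (donor) and ring B tosylate (acceptor) steer the Prins step; ring A is then switched to a tosylate (steps 6 and 7) so that the benzylic C1–O bond cannot ionise during acidic acetal cleavage.
- Stereochemistry: both centres arise in step 5, C2 from the chiral Brønsted acid (face selection) and C1 from the E geometry and the trans-diequatorial chair; no later step touches them.

Key step: step 5

Assumption: the sense of induction of the confined acid on a stilbene cannot be predicted with certainty; the enantiomer that gives the (4S,5S)-dioxane is meant, and a first run settles the choice.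

**Route**

Step 1
Reactants: 1 4-(benzyloxy)-3-methoxybenzyl alcohol
Product: 2 4-(benzyloxy)-3-methoxybenzyl bromide
Conditions: PBr3 (0.4 equiv), CH2Cl2, 0 °C
Reagents that add atoms: phosphorus tribromide, BrP(Br)Br
Why: Bromination of a primary benzylic alcohol with PBr3 (SN2 displacement on the phosphite ester) is standard, and the aryl benzyl ether should survive the short, cold reaction.

Step 2
Reactants: 2 4-(benzyloxy)-3-methoxybenzyl bromide
Product: 3 diethyl [4-(benzyloxy)-3-methoxybenzyl]phosphonate
Conditions: P(OEt)3 (neat, excess), 130 °C; excess phosphite distilled off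
Reagents that add atoms: triethyl phosphite, CCOP(OCC)OCC
Why: Michaelis–Arbuzov reaction, in which the phosphite displaces the benzylic bromide and bromide then dealkylates the phosphonium ion to the phosphonate.

Step 3
Reactants: 4 syringaldehyde (4-hydroxy-3,5-dimethoxybenzaldehyde)
Product: 5 4-formyl-2,6-dimethoxyphenyl 4-methylbenzenesulfonate
Conditions: TsCl, Et3N, DMAP (cat.), CH2Cl2, 0 °C to rt
Reagents that add atoms: p-toluenesulfonyl chloride, Cc1ccc(S(Cl)(=O)=O)cc1
Why: Sulfonylation of the phenol gives a tosylate that should withstand the base of step 4 and the acids of steps 5 and 8, and it turns the para oxygen of ring B into an acceptor.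

Step 4
Reactants: 3 diethyl [4-(benzyloxy)-3-methoxybenzyl]phosphonate; 5 4-formyl-2,6-dimethoxyphenyl 4-methylbenzenesulfonate
Product: 6 4-{(E)-2-[4-(benzyloxy)-3-methoxyphenyl]ethenyl}-2,6-dimethoxyphenyl 4-methylbenzenesulfonate (E-stilbene)
Conditions: NaH, 15-crown-5 (cat.), THF, 0 °C; then 5, 0 °C to rt
Reagents that add atoms: none
Why: Horner–Wadsworth–Emmons olefination of a benzylphosphonate anion with an aryl aldehyde should give the E-stilbene, because the addition is reversible and the anti adduct eliminates phosphate fastest.

Step 5
Reactants: 6 E-stilbene; 7 paraformaldehyde (two CH2O units)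
Product: 8 4-{(4S,5S)-4-[4-(benzyloxy)-3-methoxyphenyl]-1,3-dioxan-5-yl}-2,6-dimethoxyphenyl 4-methylbenzenesulfonate (trans-4,5-diaryl-1,3-dioxane)
Conditions: imino-imidodiphosphate acid with homochiral 3,3′-diaryl-BINOL backbones and a P=NTf group (5 mol %, the enantiomer that furnishes the (4S,5S) product), (CH2O)n (4 equiv CH2O), CHCl3/cyclohexane, 20 °C
Reagents that add atoms: formaldehyde from paraformaldehyde 7, C=O (two units)
Why: Proposed new method: the confined chiral acid should protonate formaldehyde (or its hemiformal dimer) in its pocket, the alkene should attack it through C2 in a strongly asynchronous Prins addition that builds positive charge at C1, where the para-benzyloxy group of ring A takes it up, and the oxygen of the second formaldehyde unit should then bond to C1. The closest known reaction type is the catalytic asymmetric intermolecular Prins reaction of styrenes with paraformaldehyde to 4-aryl-1,3-dioxanes under confined imino-imidodiphosphate acids, together with the classical acid-mediated Prins reaction of anethole and stilbene to 4,5-disubstituted 1,3-dioxanes; a 1,2-diaryl alkene has not been shown in the asymmetric version. The 1,3-dioxane closes by C–O bond formation of the hemiformal oxygen onto the benzylic cationic carbon (a 6-exo-type closure onto the quinoid cation) through a chair with both aryl groups equatorial. C5 of the dioxane (C2 of the target) is fixed by the chiral acid, which chooses the alkene face that meets formaldehyde; C4 (C1 of the target) follows from the E geometry in a suprafacial addition and, if the benzylic C–O bond ionises again, from re-closure to the trans-diequatorial chair. The step needs regioselectivity (carbon to C2, oxygen to C1), secured by the donor on ring A against the sulfonate on ring B, whose methoxy groups are meta to the benzylic carbon, and chemoselectivity for the alkene over the arenes, secured by the higher nucleophilicity of the 4-alkoxystyrene-type alkene and the narrow pocket of the acid.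

Step 6
Reactants: 8 trans-dioxane with ring A benzyl ether
Product: 9 4-[(4S,5S)-4-(4-hydroxy-3-methoxyphenyl)-1,3-dioxan-5-yl]-2,6-dimethoxyphenyl 4-methylbenzenesulfonate
Conditions: H2 (1 atm), Pd/C, EtOAc, rt
Reagents that add atoms: none
Why: Catalytic hydrogenolysis of the aryl benzyl ether under neutral conditions should leave the aryl tosylate and the cyclic secondary benzylic ether of the dioxane untouched, so both stereocentres are kept.

Step 7
Reactants: 9 ring A phenol
Product: 10 (4S,5S)-4-[3-methoxy-4-(tosyloxy)phenyl]-5-[3,5-dimethoxy-4-(tosyloxy)phenyl]-1,3-dioxane (bis-tosylate)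
Conditions: TsCl, Et3N, DMAP (cat.), CH2Cl2, 0 °C to rt
Reagents that add atoms: p-toluenesulfonyl chloride, Cc1ccc(S(Cl)(=O)=O)cc1
Why: Sulfonylation of the phenol turns ring A from a donor into an acceptor, so that the benzylic C1–O bond should no longer ionise in the acid of step 8.

Step 8
Reactants: 10 bis-tosylate dioxane
Product: 11 (1S,2S)-1-[3-methoxy-4-(tosyloxy)phenyl]-2-[3,5-dimethoxy-4-(tosyloxy)phenyl]propane-1,3-diol
Conditions: conc. HCl (cat.), MeOH/THF, 60 °C, dimethoxymethane distilled off
Reagents that add atoms: none
Why: Acid-catalysed transacetalisation (methanolysis of the formaldehyde acetal) should break only the O–CH2 bonds, since with both rings as sulfonates the benzylic cation is less stabilised than in a 4-phenyl-1,3-dioxane, which is opened this way with its configuration kept.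

Step 9
Reactants: 11 bis-tosylate diol
Product: 12 (1S,2S)-1-(4-hydroxy-3-methoxyphenyl)-2-(4-hydroxy-3,5-dimethoxyphenyl)propane-1,3-diol (target)
Conditions: KOH (excess), MeOH/H2O, 65 °C, under Ar; then aq. NH4Cl
Reagents that add atoms: none
Why: Alkaline hydrolysis of the aryl sulfonates by attack of hydroxide at sulfur should release both phenols, while the 1,3-diol is inert and quinone methide formation at C1 should be negligible at this temperature, so C1 and C2 keep their configuration.

**Compound list**

1 | 4-(benzyloxy)-3-methoxybenzyl alcohol | COc1cc(CO)ccc1OCc1ccccc1 | starting material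
2 | 4-(benzyloxy)-3-methoxybenzyl bromide | COc1cc(CBr)ccc1OCc1ccccc1 | intermediate
3 | diethyl [4-(benzyloxy)-3-methoxybenzyl]phosphonate | CCOP(=O)(Cc1ccc(OCc2ccccc2)c(OC)c1)OCC | intermediate
4 | syringaldehyde | COc1cc(C=O)cc(OC)c1O | starting material
5 | 4-formyl-2,6-dimethoxyphenyl 4-methylbenzenesulfonate | COc1cc(C=O)cc(OC)c1OS(=O)(=O)c1ccc(C)cc1 | intermediate
6 | 4-{(E)-2-[4-(benzyloxy)-3-methoxyphenyl]ethenyl}-2,6-dimethoxyphenyl 4-methylbenzenesulfonate | COc1cc(/C=C/c2cc(OC)c(OS(=O)(=O)c3ccc(C)cc3)c(OC)c2)ccc1OCc1ccccc1 | intermediate
7 | paraformaldehyde (as formaldehyde) | C=O | starting material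
8 | 4-{(4S,5S)-4-[4-(benzyloxy)-3-methoxyphenyl]-1,3-dioxan-5-yl}-2,6-dimethoxyphenyl 4-methylbenzenesulfonate | COc1cc([C@H]2OCOC[C@@H]2c2cc(OC)c(OS(=O)(=O)c3ccc(C)cc3)c(OC)c2)ccc1OCc1ccccc1 | intermediate
9 | 4-[(4S,5S)-4-(4-hydroxy-3-methoxyphenyl)-1,3-dioxan-5-yl]-2,6-dimethoxyphenyl 4-methylbenzenesulfonate | COc1cc([C@H]2OCOC[C@@H]2c2cc(OC)c(OS(=O)(=O)c3ccc(C)cc3)c(OC)c2)ccc1O | intermediate
10 | (4S,5S)-4-[3-methoxy-4-(tosyloxy)phenyl]-5-[3,5-dimethoxy-4-(tosyloxy)phenyl]-1,3-dioxane | COc1cc([C@H]2OCOC[C@@H]2c2cc(OC)c(OS(=O)(=O)c3ccc(C)cc3)c(OC)c2)ccc1OS(=O)(=O)c1ccc(C)cc1 | intermediate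
11 | (1S,2S)-1-[3-methoxy-4-(tosyloxy)phenyl]-2-[3,5-dimethoxy-4-(tosyloxy)phenyl]propane-1,3-diol | COc1cc([C@@H](O)[C@H](CO)c2cc(OC)c(OS(=O)(=O)c3ccc(C)cc3)c(OC)c2)ccc1OS(=O)(=O)c1ccc(C)cc1 | intermediate
12 | (1S,2S)-1-(4-hydroxy-3-methoxyphenyl)-2-(4-hydroxy-3,5-dimethoxyphenyl)propane-1,3-diol | COc1cc([C@@H](O)[C@H](CO)c2cc(OC)c(O)c(OC)c2)ccc1O | target

**Step count and risks**

Total step count: 9. Longest linear sequence: 8 steps (steps 1, 2, 4, 5, 6, 7, 8, 9, from compound 1).

Steps most likely to fail:

Step 5. The 1,2-diaryl alkene may react too slowly inside the confined pocket, the face selection may be poor, or acid-induced oligomerisation of the alkoxystilbene may take over. The fallback sets out from 6 and uses known chemistry. The Prins reaction is run with paraformaldehyde and an achiral strong acid (TfOH, 5 mol %, CH2Cl2, 0 °C), as established for stilbene and anethole. It should give the racemic trans-dioxane, that is 8 mixed with the (4R,5R)-enantiomer of 8 F1. The two are separated by preparative chromatography on a chiral stationary phase, and the (4S,5S) antipode rejoins the route at 8. The absolute configuration then comes from a resolution and not from the catalyst.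

Step 8. The formaldehyde acetal may resist methanolysis, or long heating in acid may convert the benzylic hydroxyl partly into its methyl ether with loss of configuration at C1. The fallback sets out from 10 and replaces solvolysis by acetolysis. Ac2O with catalytic H2SO4 at 0 °C opens the O–CH2–O unit by acylation. This should give the 3-O-acetyl 1-O-(acetoxymethyl) derivative of 11 F2, possibly with the 1-O-acetyl 3-O-(acetoxymethyl) derivative of 11 F3. Both are taken together through K2CO3/MeOH at 20 °C, which removes the acetates and the hemiformal but leaves the aryl tosylates. The route is rejoined at 11.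

Step 9. Hydrolysis of the ring B tosylate, flanked by two methoxy groups, may be slow. Prolonged heating in alkali could then degrade the electron-rich bisphenol by quinone methide formation at C1 or by air oxidation, and methyl tosylate formed from methoxide could O-methylate a phenoxide. The fallback sets out from 11 and cleaves the S–O bonds reductively by electron transfer instead of by attack at sulfur. Mg turnings in MeOH at 20 °C with sonication, known for aryl tosylates, release the sulfinate without heating. The product is 12 directly, and no new compound is made on this path (F0).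

Further compounds
F1 | step 5 | (4R,5R)-enantiomer of 8 | COc1cc([C@@H]2OCOC[C@H]2c2cc(OC)c(OS(=O)(=O)c3ccc(C)cc3)c(OC)c2)ccc1OCc1ccccc1
F2 | step 8 | 3-O-acetyl 1-O-(acetoxymethyl) derivative of 11 | COc1cc([C@@H](OCOC(C)=O)[C@H](COC(C)=O)c2cc(OC)c(OS(=O)(=O)c3ccc(C)cc3)c(OC)c2)ccc1OS(=O)(=O)c1ccc(C)cc1
F3 | step 8 | 1-O-acetyl 3-O-(acetoxymethyl) derivative of 11 | COc1cc([C@@H](OC(C)=O)[C@H](COCOC(C)=O)c2cc(OC)c(OS(=O)(=O)c3ccc(C)cc3)c(OC)c2)ccc1OS(=O)(=O)c1ccc(C)cc1
F0 | step 9 | none | none
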